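Assumption: locants C1–C15 follow eudesmane numbering (C10 is the quaternary carbon, C14 its CH2O carbon), and (S)-BINAP is taken to give the (S)-ketone in step 1, as it does with aryl- and alkenylboron reagents.

## Retrosynthetic overview

1. Target ⇐ C14 silyl ether ⇐ C2 reduction and diacetylation of a 1-O-(3-methylbut-2-enoyl)-9β-hydroxy enone, itself made from an α'-hydroxy enone by Evans–Tishchenko reduction (C1 ester and C9 alcohol in one operation).
2. Key disconnection C1–C2: ring A is closed by an intramolecular NHC cross-benzoin, in which the Breslow intermediate (acyl anion equivalent) of a (Z)-enal attacks the neopentyl aldehyde on C10.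
3. Keto-dialdehyde ⇐ 2-(silyloxymethyl)-5-isopropenylcyclohexenone + (Z)-alkenylmagnesium + formaldehyde: conjugate addition (C4–C5), then enolate aldol (C10–C1), both anti and relayed from C7.
4. Enone ⇐ cyclohex-2-enone by rhodium/(S)-BINAP isopropenyl addition (sets C7), desaturation and Baylis–Hillman hydroxymethylation (C14).
5. Ring order: ring B is the purchased cyclohexenone; ring A is formed by the benzoin step.

## Route

Step 1
Reactants: 1 cyclohex-2-en-1-one; 2 4,4,5,5-tetramethyl-2-(prop-1-en-2-yl)-1,3,2-dioxaborolane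
Product: 3 (S)-3-(prop-1-en-2-yl)cyclohexan-1-one
Conditions: Rh(acac)(C2H4)2 (3 mol%), (S)-BINAP (3.3 mol%), dioxane/H2O 10:1, 100 °C
Reagents that add atoms: none
Why: Hayashi–Miyaura rhodium-catalysed asymmetric 1,4-addition, in which the (S)-BINAP–alkenylrhodium species adds to one enantioface of the enone and sets C7 as (S).

Step 2
Reactants: 3 (S)-3-(prop-1-en-2-yl)cyclohexan-1-one
Product: 5 (S)-5-(prop-1-en-2-yl)cyclohex-2-en-1-one, via silyl enol ether 4 (not isolated)
Conditions: LiN(iPr)2, THF, −78 °C; Me3SiCl; then Pd(OAc)2 (1.05 equiv), MeCN, rt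
Reagents that add atoms: none
Why: Kinetic deprotonation on the side remote from the branched C3 substituent followed by Saegusa–Ito oxidation gives the 5-substituted enone without touching the stereocentre; the regioselectivity is only moderate, and the minor cross-conjugated 3-isopropenyl enone is removed by chromatography.

Step 3
Reactants: 5 (S)-5-(prop-1-en-2-yl)cyclohex-2-en-1-one; 6 formaldehyde
Product: 7 (S)-2-(hydroxymethyl)-5-(prop-1-en-2-yl)cyclohex-2-en-1-one
Conditions: 37% aq. CH2O, DMAP (20 mol%), THF/H2O, rt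
Reagents that add atoms: none
Why: Morita–Baylis–Hillman hydroxymethylation (DMAP conjugate addition, aldol with formaldehyde, elimination) places C14 on the enone α-carbon and creates no new stereocentre.

Step 4
Reactants: 7 (S)-2-(hydroxymethyl)-5-(prop-1-en-2-yl)cyclohex-2-en-1-one
Product: 8 (S)-2-{[(tert-butyldiphenylsilyl)oxy]methyl}-5-(prop-1-en-2-yl)cyclohex-2-en-1-one
Conditions: tert-butyl(chloro)diphenylsilane, imidazole, CH2Cl2, 0 °C to rt
Reagents that add atoms: tert-butyl(chloro)diphenylsilane, CC(C)(C)[Si](Cl)(c1ccccc1)c1ccccc1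
Why: Standard silylation of the primary allylic alcohol; the bulky, acid-stable silyl group resists both 1,3-migration and the later selective removal of a triethylsilyl ether.

Step 5
Reactants: 9 but-2-yn-1-ol
Product: 11 (Z)-3-iodobut-2-en-1-ol, via cyclic alkenylaluminate 10 (not isolated)
Conditions: NaAlH2(OCH2CH2OCH3)2, THF, 0 °C to rt; then I2, THF, −78 °C to 0 °C
Reagents that add atoms: iodine, II
Why: Alkoxide-directed trans-hydroalumination of the propargylic alcohol puts aluminium on C3 cis to the CH2O group, and iodinolysis with retention gives the (Z)-iodide.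

Step 6
Reactants: 11 (Z)-3-iodobut-2-en-1-ol
Product: 12 (Z)-triethyl[(3-iodobut-2-en-1-yl)oxy]silane
Conditions: chlorotriethylsilane, imidazole, CH2Cl2, 0 °C
Reagents that add atoms: chlorotriethylsilane, CC[Si](Cl)(CC)CC
Why: Standard silylation that masks the hydroxyl for the metalation in step 7 and is later removed selectively by mild acid.

Step 7
Reactants: 12 (Z)-triethyl[(3-iodobut-2-en-1-yl)oxy]silane; 8 (S)-2-{[(tert-butyldiphenylsilyl)oxy]methyl}-5-(prop-1-en-2-yl)cyclohex-2-en-1-one; 6 formaldehyde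
Product: 16 (2S,3R,5S)-2-{[(tert-butyldiphenylsilyl)oxy]methyl}-3-[(2Z)-4-hydroxybut-2-en-2-yl]-2-(hydroxymethyl)-5-(prop-1-en-2-yl)cyclohexan-1-one, via alkenylmagnesium chloride 13 (not isolated), via magnesium enolate 14 (not isolated), via triethylsilyl ether 15 (not isolated)
Conditions: iPrMgCl·LiCl, THF, 0 °C to rt; CuBr·SMe2 (10 mol%), then 8, −40 °C; CH2O (gas from cracked paraformaldehyde), −78 to −40 °C; AcOH/THF/H2O 3:1:1, rt
Reagents that add atoms: none
Why: Iodine–magnesium exchange with retention, copper-catalysed conjugate addition anti to the C7 isopropenyl group (sets C5, as with carvone) and aldol trapping of the regiodefined enolate by formaldehyde anti to the new C5 substituent (sets C10 with C1 trans and C14 cis to the side chain); acetic acid then cleaves only the triethylsilyl ether, and the cold, non-basic quench avoids silyl migration or β-elimination.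

Step 8
Reactants: 16 (the keto diol from step 7)
Product: 17 (1R,2R,4S)-1-{[(tert-butyldiphenylsilyl)oxy]methyl}-6-oxo-2-[(2Z)-4-oxobut-2-en-2-yl]-4-(prop-1-en-2-yl)cyclohexane-1-carbaldehyde
Conditions: Dess–Martin periodinane (2.6 equiv), NaHCO3, CH2Cl2, 0 °C to rt
Reagents that add atoms: none
Why: Dess–Martin oxidation converts the neopentyl and the allylic primary alcohols to aldehydes under buffered, non-basic conditions that preserve the (Z)-enal; C10 is quaternary, so nothing can epimerise.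

Step 9
Reactants: 17 (the keto dialdehyde from step 8)
Product: 18 (1R,4aR,6S,8aR)-8a-{[(tert-butyldiphenylsilyl)oxy]methyl}-1-hydroxy-4-methyl-6-(prop-1-en-2-yl)-4a,5,6,7-tetrahydronaphthalene-2,8(1H,8aH)-dione
Conditions: 2-(pentafluorophenyl)-6,7-dihydro-5H-pyrrolo[2,1-c][1,2,4]triazol-2-ium tetrafluoroborate (20 mol%), iPr2NEt (20 mol%), CH2Cl2 (0.01 M), rt
Reagents that add atoms: none
Why: Proposed new method: the triazolylidene adds to the unhindered enal aldehyde to give a Breslow intermediate (acyl anion equivalent at C2) that attacks the non-enolisable C1 aldehyde through a six-membered transition state, closing ring A trans-fused because C1 is trans to the side chain; the benzoin step is reversible, so the product settles as the conjugated 2-keto-1-ol with the equatorial 1α-hydroxyl hydrogen-bonded to C2=O; the closest known reaction type is the NHC-catalysed intramolecular crossed benzoin cyclisation, together with the acyl-anion reactivity of enals under N-pentafluorophenyl triazolium catalysis.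

Step 10
Reactants: 18 (the α'-hydroxy enone from step 9); 19 3-methylbut-2-enal
Product: 20 (1R,4aR,6S,8S,8aS)-8a-{[(tert-butyldiphenylsilyl)oxy]methyl}-8-hydroxy-4-methyl-2-oxo-6-(prop-1-en-2-yl)-1,2,4a,5,6,7,8,8a-octahydronaphthalen-1-yl 3-methylbut-2-enoate
Conditions: SmI2 (30 mol%) premixed with 19 (6 equiv), THF, −10 °C; then 18
Reagents that add atoms: none
Why: Proposed new method: Evans–Tishchenko reduction in which the hemiacetal formed from the C1 hydroxyl and the enal delivers hydride through a samarium-chelated six-membered transition state to the α face of the C9 ketone, giving the 1,3-anti (9β, axial) alcohol and leaving the oxidised aldehyde as the C1 3-methylbut-2-enoate; the closest known reaction type is the SmI2-catalysed Evans–Tishchenko reduction of β-hydroxy ketones with saturated or aromatic aldehydes, and premixing consumes divalent samarium before the α-ketol is exposed.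

Step 11
Reactants: 20 (the C1 ester from step 10)
Product: 21 (1R,2S,4aR,6S,8S,8aS)-8a-{[(tert-butyldiphenylsilyl)oxy]methyl}-2,8-dihydroxy-4-methyl-6-(prop-1-en-2-yl)-1,2,4a,5,6,7,8,8a-octahydronaphthalen-1-yl 3-methylbut-2-enoate
Conditions: NaBH4, CeCl3·7H2O, MeOH, −78 °C; AcOH quench at −78 °C
Reagents that add atoms: none
Why: Luche 1,2-reduction of the enone, with hydride arriving on the β face away from the axial C14 silyloxymethyl group (1,3-diaxial to C2) to give the 2α-alcohol cis to the C1 ester; the cold acidic quench limits 1,2-acyl migration.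

Step 12
Reactants: 21 (the diol from step 11)
Product: 22 (1R,2S,4aR,6S,8S,8aS)-2,8-bis(acetyloxy)-8a-{[(tert-butyldiphenylsilyl)oxy]methyl}-4-methyl-6-(prop-1-en-2-yl)-1,2,4a,5,6,7,8,8a-octahydronaphthalen-1-yl 3-methylbut-2-enoate
Conditions: Ac2O, DMAP, pyridine, CH2Cl2, 0 to 35 °C
Reagents that add atoms: acetic anhydride, CC(=O)OC(C)=O
Why: DMAP-catalysed acetylation of the allylic C2 and the hindered axial C9 hydroxyls, the only free hydroxyls present; no stereocentre is affected.

Step 13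
Reactants: 22 (the silyl ether from step 12)
Product: 23 (1R,2S,4aR,6S,8S,8aS)-2,8-bis(acetyloxy)-8a-(hydroxymethyl)-4-methyl-6-(prop-1-en-2-yl)-1,2,4a,5,6,7,8,8a-octahydronaphthalen-1-yl 3-methylbut-2-enoate (CNP0320218.1)
Conditions: HF·pyridine, pyridine/THF, 0 °C to rt
Reagents that add atoms: none
Why: Fluoride-mediated desilylation under mildly acidic conditions frees the C14 hydroxyl without acyl migration from O1 or O9 and without touching the esters or alkenes.

## Compound list

1 | cyclohex-2-en-1-one | O=C1C=CCCC1 | starting material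
2 | 4,4,5,5-tetramethyl-2-(prop-1-en-2-yl)-1,3,2-dioxaborolane | CC(=C)B1OC(C)(C)C(C)(C)O1 | starting material
3 | (S)-3-(prop-1-en-2-yl)cyclohexan-1-one | CC(=C)[C@H]1CCCC(=O)C1 | intermediate
4 | (S)-trimethyl{[5-(prop-1-en-2-yl)cyclohex-1-en-1-yl]oxy}silane | CC(=C)[C@H]1CCC=C(O[Si](C)(C)C)C1 | intermediate
5 | (S)-5-(prop-1-en-2-yl)cyclohex-2-en-1-one | CC(=C)[C@H]1CC=CC(=O)C1 | intermediate
6 | formaldehyde | C=O | starting material
7 | (S)-2-(hydroxymethyl)-5-(prop-1-en-2-yl)cyclohex-2-en-1-one | CC(=C)[C@H]1CC=C(CO)C(=O)C1 | intermediate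
8 | (S)-2-{[(tert-butyldiphenylsilyl)oxy]methyl}-5-(prop-1-en-2-yl)cyclohex-2-en-1-one | CC(=C)[C@H]1CC=C(CO[Si](c2ccccc2)(c2ccccc2)C(C)(C)C)C(=O)C1 | intermediate
9 | but-2-yn-1-ol | CC#CCO | starting material
10 | sodium 2,2-bis(2-methoxyethoxy)-3-methyl-2,5-dihydro-1,2-oxaluminol-2-uide (cyclic alkenylaluminate) | CC1=CCO[Al-]1(OCCOC)OCCOC.[Na+] | intermediate
11 | (Z)-3-iodobut-2-en-1-ol | C/C(I)=C/CO | intermediate
12 | (Z)-triethyl[(3-iodobut-2-en-1-yl)oxy]silane | C/C(I)=C/CO[Si](CC)(CC)CC | intermediate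
13 | chloro{(2Z)-4-[(triethylsilyl)oxy]but-2-en-2-yl}magnesium | C/C([Mg]Cl)=C/CO[Si](CC)(CC)CC | intermediate
14 | chloro{[(3R,5S)-2-{[(tert-butyldiphenylsilyl)oxy]methyl}-5-(prop-1-en-2-yl)-3-{(2Z)-4-[(triethylsilyl)oxy]but-2-en-2-yl}cyclohex-1-en-1-yl]oxy}magnesium | C=C(C)[C@@H]1CC(O[Mg]Cl)=C(CO[Si](c2ccccc2)(c2ccccc2)C(C)(C)C)[C@H](C1)/C(C)=C\CO[Si](CC)(CC)CC | intermediate
15 | (2S,3R,5S)-2-{[(tert-butyldiphenylsilyl)oxy]methyl}-2-(hydroxymethyl)-5-(prop-1-en-2-yl)-3-{(2Z)-4-[(triethylsilyl)oxy]but-2-en-2-yl}cyclohexan-1-one | C=C(C)[C@@H]1CC(=O)[C@@](CO)(CO[Si](c2ccccc2)(c2ccccc2)C(C)(C)C)[C@H](C1)/C(C)=C\CO[Si](CC)(CC)CC | intermediate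
16 | (2S,3R,5S)-2-{[(tert-butyldiphenylsilyl)oxy]methyl}-3-[(2Z)-4-hydroxybut-2-en-2-yl]-2-(hydroxymethyl)-5-(prop-1-en-2-yl)cyclohexan-1-one | C=C(C)[C@@H]1CC(=O)[C@@](CO)(CO[Si](c2ccccc2)(c2ccccc2)C(C)(C)C)[C@H](C1)/C(C)=C\CO | intermediate
17 | (1R,2R,4S)-1-{[(tert-butyldiphenylsilyl)oxy]methyl}-6-oxo-2-[(2Z)-4-oxobut-2-en-2-yl]-4-(prop-1-en-2-yl)cyclohexane-1-carbaldehyde | C=C(C)[C@@H]1CC(=O)[C@@](C=O)(CO[Si](c2ccccc2)(c2ccccc2)C(C)(C)C)[C@H](C1)/C(C)=C\C=O | intermediate
18 | (1R,4aR,6S,8aR)-8a-{[(tert-butyldiphenylsilyl)oxy]methyl}-1-hydroxy-4-methyl-6-(prop-1-en-2-yl)-4a,5,6,7-tetrahydronaphthalene-2,8(1H,8aH)-dione | C=C(C)[C@@H]1CC(=O)[C@@]2(CO[Si](c3ccccc3)(c3ccccc3)C(C)(C)C)[C@H](C1)C(C)=CC(=O)[C@@H]2O | intermediate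
19 | 3-methylbut-2-enal | CC(C)=CC=O | starting material
20 | (1R,4aR,6S,8S,8aS)-8a-{[(tert-butyldiphenylsilyl)oxy]methyl}-8-hydroxy-4-methyl-2-oxo-6-(prop-1-en-2-yl)-1,2,4a,5,6,7,8,8a-octahydronaphthalen-1-yl 3-methylbut-2-enoate | C=C(C)[C@@H]1C[C@H](O)[C@@]2(CO[Si](c3ccccc3)(c3ccccc3)C(C)(C)C)[C@H](C1)C(C)=CC(=O)[C@@H]2OC(=O)C=C(C)C | intermediate
21 | (1R,2S,4aR,6S,8S,8aS)-8a-{[(tert-butyldiphenylsilyl)oxy]methyl}-2,8-dihydroxy-4-methyl-6-(prop-1-en-2-yl)-1,2,4a,5,6,7,8,8a-octahydronaphthalen-1-yl 3-methylbut-2-enoate | C=C(C)[C@@H]1C[C@H](O)[C@@]2(CO[Si](c3ccccc3)(c3ccccc3)C(C)(C)C)[C@H](C1)C(C)=C[C@H](O)[C@@H]2OC(=O)C=C(C)C | intermediate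
22 | (1R,2S,4aR,6S,8S,8aS)-2,8-bis(acetyloxy)-8a-{[(tert-butyldiphenylsilyl)oxy]methyl}-4-methyl-6-(prop-1-en-2-yl)-1,2,4a,5,6,7,8,8a-octahydronaphthalen-1-yl 3-methylbut-2-enoate | C=C(C)[C@@H]1C[C@H](OC(C)=O)[C@@]2(CO[Si](c3ccccc3)(c3ccccc3)C(C)(C)C)[C@H](C1)C(C)=C[C@H](OC(C)=O)[C@@H]2OC(=O)C=C(C)C | intermediate
23 | (1R,2S,4aR,6S,8S,8aS)-2,8-bis(acetyloxy)-8a-(hydroxymethyl)-4-methyl-6-(prop-1-en-2-yl)-1,2,4a,5,6,7,8,8a-octahydronaphthalen-1-yl 3-methylbut-2-enoate | C=C(C)[C@@H]1C[C@H](OC(C)=O)[C@@]2(CO)[C@H](C1)C(C)=C[C@H](OC(C)=O)[C@@H]2OC(=O)C=C(C)C | target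

## Step count and risks

Total step count: 13. Longest linear sequence: 11 (steps 1–4 and 7–13, from cyclohex-2-en-1-one); steps 5–6 make the side-chain fragment.

The three steps most likely to fail:

Step 9 (benzoin ring closure). The β-keto aldehyde could be deformylated by the carbene, the Breslow intermediate could attack the C9 ketone, or the (Z)-enal could isomerise. The fallback sets out from 17 and changes the reactive species from a carbene adduct to a ketyl: SmI2 in THF/t-BuOH at −78 °C reduces the enal to its ketyl radical anion, which couples with the C1 aldehyde in a pinacol cyclisation to give the cis-1,2-diol (1R,2S,4aR,6S,8aR)-8a-{[(tert-butyldiphenylsilyl)oxy]methyl}-1,2-dihydroxy-4-methyl-6-(prop-1-en-2-yl)-1,2,4a,5,6,7-hexahydronaphthalen-8(8aH)-one F2. The configuration at C2 is immaterial, because MnO2 in CH2Cl2 then oxidises only the allylic C2 hydroxyl, and the fallback comes back to the route at 18.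

Step 10 (Evans–Tishchenko with an enal). The conjugated aldehyde may be a poor hydride donor or may oligomerise, and residual divalent samarium could attack the α-ketol. The fallback sets out from 18 and separates reduction from acylation: Me4NBH(OAc)3 in MeCN/AcOH at −20 °C delivers hydride from the C1 hydroxyl to the same face of C9 and gives the anti-diol (1R,4aR,6S,8S,8aS)-8a-{[(tert-butyldiphenylsilyl)oxy]methyl}-1,8-dihydroxy-4-methyl-6-(prop-1-en-2-yl)-4a,5,6,7,8,8a-hexahydronaphthalen-2(1H)-one F3. The equatorial C1 hydroxyl is then esterified in preference to the axial, doubly flanked C9 hydroxyl with 3-methylbut-2-enoic acid, 2,4,6-trichlorobenzoyl chloride, Et3N and DMAP, and the fallback comes back at 20.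

Step 7 (three-component coupling). The hindered α-substituted enone may need silyl activation, and the magnesium enolate may lose silanolate or trap formaldehyde poorly. The fallback sets out from 8 (with 13 made from 12 as before) and isolates a neutral enolate equivalent: the copper-catalysed addition is run with Me3SiCl to give {[(3R,5S)-2-{[(tert-butyldiphenylsilyl)oxy]methyl}-5-(prop-1-en-2-yl)-3-{(2Z)-4-[(triethylsilyl)oxy]but-2-en-2-yl}cyclohex-1-en-1-yl]oxy}trimethylsilane F1. This is hydroxymethylated with aqueous formaldehyde and Yb(OTf)3 in THF (Lewis-acid aldol of the silyl enol ether, again anti to the C5 substituent) to give 15, and acetic acid then takes the fallback back to the route at 16.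

A lesser risk is the regioselectivity of step 2, discussed in that step.

## Further compounds

F1 | step 7 | {[(3R,5S)-2-{[(tert-butyldiphenylsilyl)oxy]methyl}-5-(prop-1-en-2-yl)-3-{(2Z)-4-[(triethylsilyl)oxy]but-2-en-2-yl}cyclohex-1-en-1-yl]oxy}trimethylsilane | C=C(C)[C@@H]1CC(O[Si](C)(C)C)=C(CO[Si](c2ccccc2)(c2ccccc2)C(C)(C)C)[C@H](C1)/C(C)=C\CO[Si](CC)(CC)CC
F2 | step 9 | (1R,2S,4aR,6S,8aR)-8a-{[(tert-butyldiphenylsilyl)oxy]methyl}-1,2-dihydroxy-4-methyl-6-(prop-1-en-2-yl)-1,2,4a,5,6,7-hexahydronaphthalen-8(8aH)-one | C=C(C)[C@@H]1CC(=O)[C@@]2(CO[Si](c3ccccc3)(c3ccccc3)C(C)(C)C)[C@H](C1)C(C)=C[C@H](O)[C@@H]2O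
F3 | step 10 | (1R,4aR,6S,8S,8aS)-8a-{[(tert-butyldiphenylsilyl)oxy]methyl}-1,8-dihydroxy-4-methyl-6-(prop-1-en-2-yl)-4a,5,6,7,8,8a-hexahydronaphthalen-2(1H)-one | C=C(C)[C@@H]1C[C@H](O)[C@@]2(CO[Si](c3ccccc3)(c3ccccc3)C(C)(C)C)[C@H](C1)C(C)=CC(=O)[C@@H]2O
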